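## Structural features

The target is a (2S)-flavanone: a chroman-4-one in which benzo ring A (free phenol at C7) is fused to the dihydropyranone ring C, with an aryl group (ring B) at the only stereocentre, C2. Ring B is a 1,3,4,5-tetrasubstituted benzene: C1' is bonded to C2, C4' carries a methoxy group, C3' a prenyl group and C5' an (E)-3-hydroxy-3-methylbut-1-enyl group. With a single stereocentre there is no relative configuration to control. C2 is nevertheless fragile, because it is bonded to O1 and lies β to the C4 ketone, so base can open ring C by retro-oxa-Michael reaction to the 2'-hydroxychalcone and reclose it without selectivity. The tertiary allylic alcohol, conjugated to an electron-rich arene, ionises easily under acid (dehydration, allylic transposition). The trisubstituted prenyl alkene adds protic acid and electrophilic halogen, so late acidic or halogenating steps are excluded. The real difficulty is the contiguous, fully differentiated 3',4',5' pattern of ring B, which substitution chemistry on a phenol cannot deliver cleanly, together with a mild, late, enantioselective formation of C2. The key step exploits the fact that ring B maps onto a 2-pyrone and a ketene acetal: pyrone C3 (ester) becomes C5', pyrone C5 (bromine) becomes C1', the acetal carbon becomes C4' with its methoxy group, and the prenyl-bearing ketene acetal carbon becomes C3'.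

## Logic of the disconnections

23 to 22: the O7–Si bond is cut. The free 7-phenol is a vinylogous acid that would deactivate the enone and promote ring opening, so it is masked until the end. The forward step must remove silicon without forming a long-lived phenoxide or a strongly acidic medium.

22 to 19 and 21: the C2–C1' bond is cut. This separates the molecule into a complete ring B and a simple bicyclic enone and creates the only stereocentre in the last carbon–carbon bond-forming step. The forward step must add an aryl group to C2 with control of the enone face, under conditions that do not epimerise the product or disturb the allylic alcohol.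

19 to 16: the C1'–B bond is exchanged for C1'–Br. The bromide is an inert spectator through the side-chain chemistry and is activated only when needed. The forward step must convert the bromide in the presence of a free tertiary alcohol and two alkenes.

16 to 15, 15 to 12 and 13, 12 to 11: the carbinol C–CH3 bond, then the side-chain C=C bond, then the oxidation level of the benzylic carbon are taken back to an aryl ester. The five-carbon hydroxyalkenyl chain thereby reduces to a methyl nucleophile, a three-carbon ylide and the ester carbon. The forward steps must give the (E)-alkene and 1,2-addition to the enone.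

11 to 3 and 8: the ring-B bonds C4'–C5' and C2'–C3' are cut. This removes the whole aromatic ring and reduces a tetrasubstituted benzene to a monocyclic pyrone and an acyclic ketene acetal, with each substituent position fixed by which partner carries it. The forward step must be regioselective and must end in full aromatisation.

3 to 1: the C5–Br bond is cut, leaving a commercial pyrone. The forward step must halogenate the one remaining nucleophilic ring position.

8 to 7, and 7 to 4 and 5: the ketene acetal π bond is traced to loss of methanol from an ortho ester, and the C1–C2 bond of 7 is then cut between the ortho carbon and the homoprenyl chain. This route is chosen because an ester cannot be taken directly to its trimethyl ortho ester, and acid-based ortho ester syntheses would add HCl to the prenyl alkene. The forward steps must stay non-acidic throughout.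

21 to 20: the O–Si bond is cut, leaving a commercial hydroxychromone.

## Other disconnections considered

Alternative 1: The cut is the aryl ether bond O1–C8a of ring C at the flavan-4-ol oxidation level. In the forward sense the bromo diol A2 would be closed by intramolecular palladium-catalysed C–O coupling of the C2 carbinol with the ortho bromide of ring A (Pd(OAc)2, a bulky di-tert-butyl biaryl phosphine, Cs2CO3) to give the cis flavan-4-ol A1; oxidation at C4 and desilylation would follow. The descriptor pair (2S,4S) belongs to the 2,4-cis isomer, which needs opposite chirality tags at C2 and C4 in line notation (identical tags would describe the trans (2S,4R) isomer), and A1 is written that way below. The configuration at C4 is immaterial because that carbinol is oxidised.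
- In favour: the C2–O bond is never broken, no ketone is present during ring closure, and C2 can be set earlier by a well-understood asymmetric reduction or aldol. On configurational security of C2 during ring formation this alternative is the equal or the better of the chosen plan.
- Against: secondary benzylic palladium alkoxides are prone to β-hydride elimination, which would give a ketone and the debrominated arene. A2 carries two stereocentres although the target has one, so a stereocentre and an oxidation level are built and then destroyed.
- Comparison on structure: the fully substituted ring B still has to be made, so a ring-B construction such as the pyrone annulation leading to 11 would be needed upstream in any case.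
- Comparison on mechanism: the chosen plan creates C2 in one catalytic addition to a commercial enone; the alternative spreads the same task over an aldol, a reduction and a coupling.
- Comparison on step economy: the alternative would be at least three steps longer.

Alternative 2: The cut is C4a–C5 and C8–C8a, so that ring A is grown on a preformed chiral ring C. In the forward sense the bromo dihydropyranone A4 would serve as dienophile towards the silyloxy diene A5; the CH2 terminus of A5 would bond to the future C8a and the methoxy-bearing terminus to the future C4a, and loss of methanol and HBr would give the phenol A3.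
- In favour: the C2 stereocentre could come from a catalytic asymmetric hetero-Diels–Alder reaction of an aryl aldehyde, a reaction type with deep precedent. The 7-hydroxyl appears with the right regiochemistry and without a protecting group. On protecting-group economy this alternative is the better of the two, and on confidence in the stereocentre-forming reaction type it is at least the equal.
- Against: the C5=C6 bond of a β-alkoxy enone is a poor dienophile, so heat or a Lewis acid would be needed, and under either the 2-aryl dihydropyranone can open by β-elimination at C2.
- Comparison on structure: A3 carries two equivalent bromines on ring B, so the prenyl and hydroxyalkenyl groups would have to be introduced by a statistical mono-coupling followed by a second coupling, both on a base-sensitive free-phenol flavanone. The chosen plan differentiates C3' and C5' in the ring-forming step itself.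
- Comparison on mechanism: the alternative relies on a normal-demand cycloaddition of electronically mismatched partners; the chosen plan uses a polarity-matched inverse-demand cycloaddition.
- Comparison on step economy: the two late cross-couplings and the statistical loss outweigh the two protecting-group steps saved.

Alternative 3: The cut is C3–C4, made as the C3=C4 bond of a 4-silyloxy-2H-chromene. In the forward sense the diene A7 (an (S)-configured aryl 1-arylallyl ether with an ortho 1-silyloxyvinyl group) would undergo ring-closing metathesis with a second-generation Hoveyda–Grubbs catalyst and loss of ethylene to give A6. Hydrolysis of the enol ether, a Heck reaction of the aryl bromide with the allylic alcohol A8, and desilylation would follow.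
- In favour: ring C is closed under neutral conditions that do not touch C2, and the ketone is unmasked late. The side chain would be installed in one Heck step from the bromide instead of three steps from an ester; on that point the alternative is the better.
- Against: the prenyl group is a trisubstituted alkene that ruthenium alkylidenes can engage (truncation with loss of isobutene, cross-metathesis). Ring closure onto an electron-rich 1,1-disubstituted silyl enol ether is slow, which gives these side reactions time.
- Further against: the doubly activated benzylic and allylic aryl ether of A7 can ionise or rearrange on heating, and a Heck reaction on a flavanone needs base and heat, which invites retro-oxa-Michael opening.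
- Comparison on structure: ring B of A7 needs the same contiguous pattern (bromide in place of ester), so the ring-B problem is not removed.
- Comparison on mechanism: chemoselectivity of the metal carbene against the prenyl alkene is the main liability and has no counterpart in the chosen plan.
- Comparison on step economy: roughly equal overall; the shorter side-chain installation is offset by the longer assembly of A7.

Key step: step 4

Remark: an ester cannot practically be converted into its trimethyl ortho ester and the nitrile/HCl/methanol route would hydrochlorinate the trisubstituted alkene, so 7 is made from a Grignard reagent and tetramethyl orthocarbonate.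

Remark: the sense of induction in step 10 is assigned by analogy with cyclic enones; a model addition of phenylboronic acid to 21 is assumed to confirm it before 19 is committed, and the ligand antipode is exchanged if needed.

## Route

Step 1
Reactants: 1 methyl 2-oxo-2H-pyran-3-carboxylate
Product: 3 methyl 5-bromo-2-oxo-2H-pyran-3-carboxylate, via 5,6-dibromide adduct 2 (not isolated)
Conditions: Br2 (1.1 equiv), CH2Cl2, 0 °C to rt; then Et3N (1.2 equiv), 0 °C
Reagents that add atoms: bromine, BrBr
Why: Addition–elimination bromination of a 2-pyrone: C5 is the enol-ether β-carbon and the only nucleophilic ring position left once C3 bears the ester, so Br2 adds across C5=C6 and the amine removes HBr (H5 and the anomeric C6 bromide) to restore the pyrone.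

Step 2
Reactants: 4 5-bromo-2-methylpent-2-ene; 5 tetramethyl orthocarbonate
Product: 7 1,1,1-trimethoxy-5-methylhex-4-ene, via homoprenyl Grignard reagent 6 (not isolated)
Conditions: Mg, 1,2-dibromoethane (cat.), Et2O, reflux; then 5 (1.5 equiv), toluene, 60 °C; cold aq. NaHCO3; distillation
Reagents that add atoms: none
Why: Grignard formation and substitution of one methoxide of the orthocarbonate (Tschitschibabin-type ortho ester synthesis); the product ortho ester is far less electrophilic than 5, so the reaction should stop after one substitution, and no acid ever meets the trisubstituted alkene.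

Step 3
Reactants: 7 1,1,1-trimethoxy-5-methylhex-4-ene
Product: 8 1,1-dimethoxy-5-methylhexa-1,4-diene
Conditions: Me3SiOTf (1.05 equiv), i-Pr2NEt (1.5 equiv), CH2Cl2, −20 °C to rt; pentane extraction; bulb-to-bulb distillation from K2CO3
Reagents that add atoms: none
Why: Elimination of methanol from an ortho ester: the silyl triflate abstracts a methoxide to give a dialkoxycarbenium ion, which the hindered amine deprotonates at its only α-CH2 (the ortho ester counterpart of the Lewis acid/amine acetal-to-enol ether elimination); the skipped prenyl alkene is not involved and the product is kept over base and used at once.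

Step 4
Reactants: 3 methyl 5-bromo-2-oxo-2H-pyran-3-carboxylate; 8 1,1-dimethoxy-5-methylhexa-1,4-diene
Product: 11 methyl 5-bromo-2-methoxy-3-(3-methylbut-2-enyl)benzoate, via bicyclic lactone cycloadduct 9 (not isolated), via dimethoxycyclohexadiene 10 (not isolated)
Conditions: 8 (3 equiv), toluene, base-washed sealed tube, 110 °C, then 140 °C
Reagents that add atoms: none
Why: The pyrone 3 is an electron-poor diene (C3=C4–C5=C6, LUMO lowered by the lactone carbonyl, the C3 ester and the C5 bromine) and 8 is a strongly electron-rich 2π partner, so a thermal inverse-electron-demand Diels–Alder reaction should join pyrone C6 to the prenyl-bearing carbon of 8 (future C2'–C3') and pyrone C3 to the acetal carbon (future C4'–C5'), giving the bridged lactone 9. Retro-(4+2) extrusion of CO2 from 9 gives the cyclohexadiene 10, and loss of methanol from its C(OMe)2–CH unit, driven by aromatisation, gives 11; the closest known reaction type is the salicylate-forming annulation of 3-carbomethoxy-2-pyrones with 1,1-dimethoxyethene. Ring B is therefore closed by an intermolecular (4+2) cycloaddition followed by cycloreversion, both new ring bonds being formed in one operation. No stereocentre survives, since the centres of 9 and 10 are erased on aromatisation and endo/exo selectivity is irrelevant. The step needs regioselectivity, and matched polarity secures it: the nucleophilic β-carbon of the ketene acetal attacks C6, the electrophilic terminus of the doubly activated dienoate, while the developing dialkoxycarbenium centre bonds to C3, where the ester stabilises negative charge, so the methoxy group must end up between the prenyl group and the ester. It also needs chemoselectivity between the two alkenes of 8, which the very large difference in nucleophilicity between the ketene acetal and the prenyl double bond provides. The bromine stays on an sp2 carbon throughout and cannot be eliminated, and the only hydrogen that can leave with methoxide is the one on the prenyl-bearing carbon, so aromatisation has a single outcome.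

Step 5
Reactants: 11 methyl 5-bromo-2-methoxy-3-(3-methylbut-2-enyl)benzoate
Product: 12 [5-bromo-2-methoxy-3-(3-methylbut-2-enyl)phenyl]methanol
Conditions: i-Bu2AlH (2.5 equiv), CH2Cl2, −78 to 0 °C; aq. potassium sodium tartrate
Reagents that add atoms: none
Why: Hydride reduction of the aryl ester to the benzylic alcohol; the aryl bromide, the aryl methyl ether and the trisubstituted alkene are inert to i-Bu2AlH at low temperature.

Step 6
Reactants: 12 [5-bromo-2-methoxy-3-(3-methylbut-2-enyl)phenyl]methanol; 13 1-(triphenylphosphoranylidene)propan-2-one
Product: 15 (E)-4-[5-bromo-2-methoxy-3-(3-methylbut-2-enyl)phenyl]but-3-en-2-one, via aldehyde 14 (not isolated)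
Conditions: MnO2 (activated, 10 equiv), 13 (1.3 equiv), toluene, 90 °C
Reagents that add atoms: none
Why: Tandem oxidation–Wittig reaction: MnO2 oxidises only the benzylic alcohol and the stabilised keto-ylide traps the aldehyde as it forms, the stabilised-ylide olefination giving the (E)-enone.

Step 7
Reactants: 15 (E)-4-[5-bromo-2-methoxy-3-(3-methylbut-2-enyl)phenyl]but-3-en-2-one
Product: 16 (E)-4-[5-bromo-2-methoxy-3-(3-methylbut-2-enyl)phenyl]-2-methylbut-3-en-2-ol
Conditions: MeMgBr (1.5 equiv), THF, −78 to 0 °C; pH 7 phosphate buffer
Reagents that add atoms: methylmagnesium bromide, C[Mg]Br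
Why: Grignard 1,2-addition of the hard methyl nucleophile to the β-aryl enone carbonyl should give the tertiary allylic alcohol; the aryl bromide does not exchange with MeMgBr at low temperature and the neutral work-up avoids ionisation of the new alcohol.

Step 8
Reactants: 16 (E)-4-[5-bromo-2-methoxy-3-(3-methylbut-2-enyl)phenyl]-2-methylbut-3-en-2-ol
Product: 19 [3-[(E)-3-hydroxy-3-methylbut-1-enyl]-4-methoxy-5-(3-methylbut-2-enyl)phenyl]boronic acid, via dilithiated aryllithium alkoxide 17 (not isolated), via lithium triisopropoxyborate complex 18 (not isolated)
Conditions: n-BuLi (2.2 equiv), THF, −78 °C; B(Oi-Pr)3 (3 equiv), −78 °C to rt; aq. NH4Cl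
Reagents that add atoms: triisopropyl borate, CC(C)OB(OC(C)C)OC(C)C; water, O
Why: Lithiation–borylation: the first equivalent of base deprotonates the alcohol, bromine–lithium exchange at −78 °C is faster than any deprotonation at carbon, and the borate traps the aryllithium; mildly buffered hydrolysis frees the boronic acid without ionising the tertiary allylic alcohol.

Step 9
Reactants: 20 7-hydroxy-4H-chromen-4-one
Product: 21 7-[tri(propan-2-yl)silyl]oxy-4H-chromen-4-one
Conditions: i-Pr3SiCl (1.2 equiv), imidazole (2.5 equiv), DMF, rt
Reagents that add atoms: chlorotri(propan-2-yl)silane, CC(C)[Si](Cl)(C(C)C)C(C)C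
Why: Imidazole-promoted silylation of the acidic 7-phenol masks the vinylogous acid that would otherwise deactivate the enone and protonate the aryl–rhodium intermediate of step 10; the bulky silyl group should tolerate the aqueous conditions of that step.

Step 10
Reactants: 19 [3-[(E)-3-hydroxy-3-methylbut-1-enyl]-4-methoxy-5-(3-methylbut-2-enyl)phenyl]boronic acid; 21 7-[tri(propan-2-yl)silyl]oxy-4H-chromen-4-one
Product: 22 (2S)-2-[3-[(E)-3-hydroxy-3-methylbut-1-enyl]-4-methoxy-5-(3-methylbut-2-enyl)phenyl]-7-[tri(propan-2-yl)silyl]oxy-2,3-dihydro-4H-chromen-4-one
Conditions: [Rh(OH)((S)-MeO-F12-BIPHEP)]2 (3 mol % Rh), 21 (1.5 equiv), CH2Cl2/H2O (10:1), 20 °C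
Reagents that add atoms: none
Why: Rhodium-catalysed asymmetric 1,4-addition of an arylboronic acid to a chromone (Hayashi–Miyaura reaction): transmetalation to an aryl–rhodium species, enantioface-selective insertion of C2=C3 and protonolysis of the oxa-π-allyl by water. The C2 stereocentre is set by the chiral bisphosphine, which must deliver the aryl group to the Re face of C2 (O1 > C3 > H) to give 2S, the (S)-ligand being chosen by analogy with cyclic enones. Base-free conditions should keep the flavanone from ring opening, and the excess of 21 suppresses a second addition to the product ketone.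

Step 11
Reactants: 22 (2S)-2-[3-[(E)-3-hydroxy-3-methylbut-1-enyl]-4-methoxy-5-(3-methylbut-2-enyl)phenyl]-7-[tri(propan-2-yl)silyl]oxy-2,3-dihydro-4H-chromen-4-one
Product: 23 (2S)-7-hydroxy-2-[3-[(E)-3-hydroxy-3-methylbut-1-enyl]-4-methoxy-5-(3-methylbut-2-enyl)phenyl]-2,3-dihydro-4H-chromen-4-one
Conditions: Bu4NF (1.1 equiv), AcOH (1.5 equiv), THF, 0 °C
Reagents that add atoms: none
Why: Fluoride cleavage of the aryl silyl ether buffered with acetic acid: the phenoxide is protonated as it forms, so neither base-mediated retro-oxa-Michael opening at C2 nor acid ionisation of the tertiary allylic alcohol should occur.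

## Compound list

1 | methyl 2-oxo-2H-pyran-3-carboxylate | COC(=O)c1cccoc1=O | starting material
2 | methyl 5,6-dibromo-2-oxo-5,6-dihydro-2H-pyran-3-carboxylate (racemic, diastereomer mixture) | COC(=O)C1=CC(Br)C(Br)OC1=O | intermediate
3 | methyl 5-bromo-2-oxo-2H-pyran-3-carboxylate | COC(=O)c1cc(Br)coc1=O | intermediate
4 | 5-bromo-2-methylpent-2-ene | CC(C)=CCCBr | starting material
5 | tetramethyl orthocarbonate (tetramethoxymethane) | COC(OC)(OC)OC | starting material
6 | (4-methylpent-3-enyl)magnesium bromide | CC(C)=CCC[Mg]Br | intermediate
7 | 1,1,1-trimethoxy-5-methylhex-4-ene | COC(OC)(OC)CCC=C(C)C | intermediate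
8 | 1,1-dimethoxy-5-methylhexa-1,4-diene | COC(OC)=CCC=C(C)C | intermediate
9 | methyl 6-bromo-8,8-dimethoxy-7-(3-methylbut-2-enyl)-3-oxo-2-oxabicyclo[2.2.2]oct-5-ene-4-carboxylate (racemic, diastereomer mixture) | O=C1OC2C(Br)=CC1(C(=O)OC)C(OC)(OC)C2CC=C(C)C | intermediate
10 | methyl 3-bromo-6,6-dimethoxy-5-(3-methylbut-2-enyl)cyclohexa-1,3-diene-1-carboxylate (racemic) | COC(=O)C1=CC(Br)=CC(CC=C(C)C)C1(OC)OC | intermediate
11 | methyl 5-bromo-2-methoxy-3-(3-methylbut-2-enyl)benzoate | COC(=O)c1cc(Br)cc(CC=C(C)C)c1OC | intermediate
12 | [5-bromo-2-methoxy-3-(3-methylbut-2-enyl)phenyl]methanol | OCc1cc(Br)cc(CC=C(C)C)c1OC | intermediate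
13 | 1-(triphenylphosphoranylidene)propan-2-one | CC(=O)C=P(c1ccccc1)(c1ccccc1)c1ccccc1 | starting material
14 | 5-bromo-2-methoxy-3-(3-methylbut-2-enyl)benzaldehyde | O=Cc1cc(Br)cc(CC=C(C)C)c1OC | intermediate
15 | (E)-4-[5-bromo-2-methoxy-3-(3-methylbut-2-enyl)phenyl]but-3-en-2-one | CC(=O)/C=C/c1cc(Br)cc(CC=C(C)C)c1OC | intermediate
16 | (E)-4-[5-bromo-2-methoxy-3-(3-methylbut-2-enyl)phenyl]-2-methylbut-3-en-2-ol | CC(C)(O)/C=C/c1cc(Br)cc(CC=C(C)C)c1OC | intermediate
17 | lithium (E)-4-[5-lithio-2-methoxy-3-(3-methylbut-2-enyl)phenyl]-2-methylbut-3-en-2-olate | [Li]c1cc(CC=C(C)C)c(OC)c(/C=C/C(C)(C)O[Li])c1 | intermediate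
18 | dilithium salt of the triisopropoxy[3-[(E)-3-oxido-3-methylbut-1-enyl]-4-methoxy-5-(3-methylbut-2-enyl)phenyl]borate | CC(C)O[B-](OC(C)C)(OC(C)C)c1cc(CC=C(C)C)c(OC)c(/C=C/C(C)(C)[O-])c1.[Li+].[Li+] | intermediate
19 | [3-[(E)-3-hydroxy-3-methylbut-1-enyl]-4-methoxy-5-(3-methylbut-2-enyl)phenyl]boronic acid | COc1c(/C=C/C(C)(C)O)cc(B(O)O)cc1CC=C(C)C | intermediate
20 | 7-hydroxy-4H-chromen-4-one | O=c1ccoc2cc(O)ccc12 | starting material
21 | 7-[tri(propan-2-yl)silyl]oxy-4H-chromen-4-one | O=c1ccoc2cc(O[Si](C(C)C)(C(C)C)C(C)C)ccc12 | intermediate
22 | (2S)-2-[3-[(E)-3-hydroxy-3-methylbut-1-enyl]-4-methoxy-5-(3-methylbut-2-enyl)phenyl]-7-[tri(propan-2-yl)silyl]oxy-2,3-dihydro-4H-chromen-4-one | COc1c(/C=C/C(C)(C)O)cc([C@@H]2CC(=O)c3ccc(O[Si](C(C)C)(C(C)C)C(C)C)cc3O2)cc1CC=C(C)C | intermediate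
23 | (2S)-7-hydroxy-2-[3-[(E)-3-hydroxy-3-methylbut-1-enyl]-4-methoxy-5-(3-methylbut-2-enyl)phenyl]-2,3-dihydro-4H-chromen-4-one | COc1c(/C=C/C(C)(C)O)cc([C@@H]2CC(=O)c3ccc(O)cc3O2)cc1CC=C(C)C | target

## Step count and least certain steps

Total step count: 11. Longest linear sequence: 9 steps (steps 2, 3, 4, 5, 6, 7, 8, 10 and 11, from 4 and 5); steps 1 and 9 are side branches.

Step 4 (key step). The most likely failure is a cycloaddition that is slowed by the β-substituent of the ketene acetal to the point where thermal or trace-acid decay of 8 (hydrolysis to the methyl ester, oligomerisation) outruns it, or a stepwise zwitterionic addition at C6 that opens the pyrone instead of closing the bicycle. The fallback sets out from 3 and returns at 11: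
- 3 is heated with commercial 1,1-dimethoxyethene, the unsubstituted ketene acetal for which this annulation is best established, to give methyl 5-bromo-2-methoxybenzoate F1.
- BCl3 cleaves the methyl ether chelated to the ester carbonyl to give methyl 5-bromo-2-hydroxybenzoate F2.
- O-Allylation catalysed by Pd(PPh3)4 (zerovalent palladium) with tert-butyl 2-methylbut-3-en-2-yl carbonate gives the tertiary allyl ether methyl 5-bromo-2-(2-methylbut-3-en-2-yloxy)benzoate F3.
- Aromatic Claisen rearrangement moves the group, with allylic inversion, to the only free ortho position and gives methyl 5-bromo-2-hydroxy-3-(3-methylbut-2-enyl)benzoate F4.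
- O-Methylation with MeI and K2CO3 returns 11.

This replaces the convergent ring construction by a longer linear sequence on a preformed arene.

Step 3. The most likely failure is capture of the newly formed ketene acetal by the dialkoxycarbenium ion (Claisen-type self-condensation), or hydrolysis to the ester during isolation. The fallback sets out from 7 and 3 and returns at 11: 8 is not isolated. Instead 3 is heated with an excess of 7 and a catalytic amount of pivalic acid at about 160 °C in a sealed vessel, so that 8 is formed in low stationary concentration by reversible loss of methanol and is intercepted by the pyrone as it forms.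

Step 10. The most likely failures are insufficient discrimination of the enone faces with this heavily substituted aryl group, and protodeboronation competing with transmetalation. The fallback sets out from 19 and 21 and returns at 22. The addition is run with the achiral catalyst [Rh(OH)(cod)]2 to give the racemic 2-aryl-7-[tri(propan-2-yl)silyl]oxychroman-4-one F5. Preparative chromatography on a polysaccharide-carbamate chiral stationary phase then separates 22 from its (2R)-enantiomer F6, which can be recycled by base-mediated ring opening and reclosure. This trades catalytic asymmetric induction for resolution.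

Step 8. The most likely failures are alkylation of the aryllithium by the butyl bromide formed in the exchange, deprotonation at the doubly activated benzylic–allylic CH2 of the prenyl group, and protonation of the aryllithium to debrominated material. The fallback sets out from 16 and returns at 19. Miyaura borylation (Pd(dppf)Cl2, bis(pinacolato)diboron, KOAc, dioxane, 85 °C) gives the chromatographable pinacol ester 2-[3-[(E)-3-hydroxy-3-methylbut-1-enyl]-4-methoxy-5-(3-methylbut-2-enyl)phenyl]-4,4,5,5-tetramethyl-1,3,2-dioxaborolane F7. Oxidative cleavage of the pinacol unit with NaIO4 and NH4OAc in aqueous acetone then frees 19. Catalytic borylation thus replaces the organolithium.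

Step 11. The most likely failure is erosion of the C2 configuration through phenoxide- or enolate-triggered ring opening if the buffering is inadequate, or ionisation of the tertiary allylic alcohol if the medium is made too acidic. The fallback sets out from 19 and 20 and returns at 23: the silyl group is omitted, and the rhodium-catalysed addition of step 10 is run directly on the free phenol 20 under the same base-free conditions, so that no deprotection is needed.

## Further compounds

F1 | step 4 | methyl 5-bromo-2-methoxybenzoate | COC(=O)c1cc(Br)ccc1OC
F2 | step 4 | methyl 5-bromo-2-hydroxybenzoate | COC(=O)c1cc(Br)ccc1O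
F3 | step 4 | methyl 5-bromo-2-(2-methylbut-3-en-2-yloxy)benzoate | COC(=O)c1cc(Br)ccc1OC(C)(C)C=C
F4 | step 4 | methyl 5-bromo-2-hydroxy-3-(3-methylbut-2-enyl)benzoate | COC(=O)c1cc(Br)cc(CC=C(C)C)c1O
F0 | step 3 | none | none
F5 | step 10 | racemic 2-[3-[(E)-3-hydroxy-3-methylbut-1-enyl]-4-methoxy-5-(3-methylbut-2-enyl)phenyl]-7-[tri(propan-2-yl)silyl]oxy-2,3-dihydro-4H-chromen-4-one | COc1c(/C=C/C(C)(C)O)cc(C2CC(=O)c3ccc(O[Si](C(C)C)(C(C)C)C(C)C)cc3O2)cc1CC=C(C)C
F6 | step 10 | (2R)-2-[3-[(E)-3-hydroxy-3-methylbut-1-enyl]-4-methoxy-5-(3-methylbut-2-enyl)phenyl]-7-[tri(propan-2-yl)silyl]oxy-2,3-dihydro-4H-chromen-4-one | COc1c(/C=C/C(C)(C)O)cc([C@H]2CC(=O)c3ccc(O[Si](C(C)C)(C(C)C)C(C)C)cc3O2)cc1CC=C(C)C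
F7 | step 8 | 2-[3-[(E)-3-hydroxy-3-methylbut-1-enyl]-4-methoxy-5-(3-methylbut-2-enyl)phenyl]-4,4,5,5-tetramethyl-1,3,2-dioxaborolane | COc1c(/C=C/C(C)(C)O)cc(B2OC(C)(C)C(C)(C)O2)cc1CC=C(C)C
F0 | step 11 | none | none
A1 | alternative 1 | (2S,4S)-2-[3-[(E)-3-hydroxy-3-methylbut-1-enyl]-4-methoxy-5-(3-methylbut-2-enyl)phenyl]-7-[tri(propan-2-yl)silyl]oxy-3,4-dihydro-2H-chromen-4-ol (2,4-cis) | COc1c(/C=C/C(C)(C)O)cc([C@@H]2C[C@H](O)c3ccc(O[Si](C(C)C)(C(C)C)C(C)C)cc3O2)cc1CC=C(C)C
A2 | alternative 1 | (1S,3S)-1-[2-bromo-4-[tri(propan-2-yl)silyl]oxyphenyl]-3-[3-[(E)-3-hydroxy-3-methylbut-1-enyl]-4-methoxy-5-(3-methylbut-2-enyl)phenyl]propane-1,3-diol | COc1c(/C=C/C(C)(C)O)cc([C@@H](O)C[C@H](O)c2ccc(O[Si](C(C)C)(C(C)C)C(C)C)cc2Br)cc1CC=C(C)C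
A3 | alternative 2 | (2S)-2-(3,5-dibromo-4-methoxyphenyl)-7-hydroxy-2,3-dihydro-4H-chromen-4-one | COc1c(Br)cc([C@@H]2CC(=O)c3ccc(O)cc3O2)cc1Br
A4 | alternative 2 | (2S)-5-bromo-2-(3,5-dibromo-4-methoxyphenyl)-2,3-dihydro-4H-pyran-4-one | COc1c(Br)cc([C@@H]2CC(=O)C(Br)=CO2)cc1Br
A5 | alternative 2 | (E)-1-methoxy-3-(trimethylsilyloxy)buta-1,3-diene | CO/C=C/C(=C)O[Si](C)(C)C
A6 | alternative 3 | (2S)-2-[3-bromo-4-methoxy-5-(3-methylbut-2-enyl)phenyl]-4-(tert-butyldimethylsilyloxy)-7-[tri(propan-2-yl)silyl]oxy-2H-chromene | COc1c(Br)cc([C@@H]2C=C(O[Si](C)(C)C(C)(C)C)c3ccc(O[Si](C(C)C)(C(C)C)C(C)C)cc3O2)cc1CC=C(C)C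
A7 | alternative 3 | tert-butyl-[1-[2-[(1S)-1-[3-bromo-4-methoxy-5-(3-methylbut-2-enyl)phenyl]prop-2-enoxy]-4-[tri(propan-2-yl)silyl]oxyphenyl]ethenoxy]dimethylsilane | COc1c(Br)cc([C@H](C=C)Oc2cc(O[Si](C(C)C)(C(C)C)C(C)C)ccc2C(=C)O[Si](C)(C)C(C)(C)C)cc1CC=C(C)C
A8 | alternative 3 | 2-methylbut-3-en-2-ol | C=CC(C)(C)O
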